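**Plan**

1. Retrosynthesis: the C1/C10 epoxide, the C8 isobutyrate, the C11=C13 methylene and the lactone C12–O6 bond are removed first; the C6 carbinol becomes a ketone, and a C6–C10 bond is then put back across the ten-membered ring (retro-Grob).
2. Enabling feature (germacrane numbering): the lactone carbinol carbon C6 and the epoxide carbon C10 face each other across the ring, and the other epoxide carbon C1 is the neighbour of C10. A C6–C10 bond therefore splits the ring into a cyclopentane (C6–C7–C8–C9–C10, carrying C7 and C8) and a cycloheptene (C6–C5=C4–C3–C2–C1–C10, where C4=C5 can only be cis), with O6–C6–C10–C1–O as a 1,3-diol.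
3. Forward, the cyclopentane is present from the start in (1R,5S)-2-oxabicyclo[3.3.0]oct-6-en-3-one. C10–C1 (aldol-type coupling), C10–C14 (enolate alkylation) and C6–C5 (vinyl addition) are attached, and ring-closing metathesis (C4=C5) adds the cycloheptene.
4. Directed reduction at C1, mesylation and fragmentation of the trans-fused hydroazulene (its C6, C10 and C1 centres vanish in the key step) uncover the ten-membered dienone. The γ-lactone (C6 reduction, oxidative lactonisation, methylenation), the C8 ester and finally the epoxide follow.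
5. Stereochemistry: C7 and C8 come from the cis ring fusion of the starting lactone. The transient centres C10, C6 and C1 are set by attack anti to the C7 arm and by hydroxyl-directed hydride delivery. The C1=C10 geometry follows from the anti-periplanar fragmentation, and C4=C5 from ring size.
6. C6 is set by an oxazaborolidine-catalysed reduction, and C1/C10 by Sharpless epoxidation with L-(+)-diethyl tartrate.

Key step: step 15

Remark on numbering: germacrane numbers are used for all intermediates; β is the face of the cyclopentane that bears the C7 arm (C11–C12) and the C8 oxygen, α the opposite face.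
Assumption: in step 16 the alkenyl carbon C5 is taken to act as the larger ketone substituent towards the oxazaborolidine, as is usual for enones.
Remark: the C1 carbinol in 11–17 is carried as both epimers (their SMILES leave C1 open), because it is oxidised to the ketone in step 11 and reset in step 13.
Remark: both enantiomers of lactone 1 are commercial; 4-methoxybenzyl chloromethyl ether (step 9) is prepared just before use.

**Route**

Step 1
Reactants: 1 (1R,5S)-2-oxabicyclo[3.3.0]oct-6-en-3-one
Product: 2 (1R,2S)-2-(2-hydroxyethyl)cyclopent-3-en-1-ol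
Conditions: LiAlH4, THF, 0 °C to rt
Reagents that add atoms: none
Why: Hydride reduction of the lactone to the diol touches neither stereocentre, so the cis relation of the C8 oxygen and the C7 two-carbon arm is taken over from the ring fusion of 1.

Step 2
Reactants: 2 (1R,2S)-2-(2-hydroxyethyl)cyclopent-3-en-1-ol
Product: 3 bis(tert-butyldimethylsilyl) ether of 2
Conditions: TBSCl, imidazole, DMF, rt
Reagents that add atoms: tert-butyldimethylsilyl chloride, CC(C)(C)[Si](C)(C)Cl
Why: Silyl ether formation at the primary C12 and secondary C8 hydroxyls should proceed without affecting a stereocentre.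

Step 3
Reactants: 3 bis(tert-butyldimethylsilyl) ether of 2
Product: 4 α-epoxide of 3 (C6–C10 epoxide)
Conditions: mCPBA, NaHCO3, CH2Cl2, 0 °C
Reagents that add atoms: 3-chloroperoxybenzoic acid, OOC(=O)c1cccc(Cl)c1
Why: Prilezhaev epoxidation should take place on the α face, opposite to the allylic C7 arm and the homoallylic silyloxy group, which fixes both epoxide carbons.

Step 4
Reactants: 4 α-epoxide of 3
Product: 7 (1R,4R,5S)-4-(tert-butyldimethylsilyloxy)-5-[2-(tert-butyldimethylsilyloxy)ethyl]cyclopent-2-en-1-ol, via hydroxy selenide 5 (not isolated), via selenoxide 6 (not isolated)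
Conditions: PhSeSePh, NaBH4, EtOH, 60 °C; then H2O2 (30 %), THF, 0 °C to rt
Reagents that add atoms: none
Why: In this Sharpless–Lauer transposition of an epoxide into an allylic alcohol the selenolate should open the epoxide trans at C10, the carbon remote from the C7 arm, and the selenoxide should eliminate syn towards C9, away from the carbinol, leaving the C6 hydroxyl (α) and the C9=C10 alkene.

Step 5
Reactants: 7 allylic alcohol
Product: 8 (4R,5R)-4-(tert-butyldimethylsilyloxy)-5-[2-(tert-butyldimethylsilyloxy)ethyl]cyclopent-2-en-1-one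
Conditions: Dess–Martin periodinane, NaHCO3, CH2Cl2, 0 °C
Reagents that add atoms: none
Why: Dess–Martin oxidation under buffered, non-basic conditions should give the cis-4,5-disubstituted cyclopentenone without enolisation at C7.

Step 6
Reactants: 9 4-methylpent-4-en-1-ol
Product: 10 4-methylpent-4-enal
Conditions: Dess–Martin periodinane, CH2Cl2, 0 °C to rt; used as a CH2Cl2 solution
Reagents that add atoms: none
Why: Dess–Martin oxidation of a primary alcohol stops at the aldehyde, and the volatile product is carried on in solution.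

Step 7
Reactants: 8 cis-4,5-disubstituted cyclopentenone; 10 4-methylpent-4-enal
Product: 12 enone carrying the 1-hydroxy-4-methylpent-4-enyl group at C10 (both C1 epimers), via iodo aldol adduct 11 (not isolated)
Conditions: Et2AlI, CH2Cl2, −78 to −20 °C; then Et3N, 0 °C
Reagents that add atoms: none
Why: This Morita–Baylis–Hillman-type coupling (iodide adds to C9, the aluminium enolate attacks the aldehyde through C10, loss of HI restores the enone) is chosen because it avoids basic enolisation next to the C8 silyloxy group; the C1 carbinol is expected as both epimers, which does not matter because C1 is oxidised in step 11.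

Step 8
Reactants: 12 Baylis–Hillman-type adduct
Product: 13 trimethylsilyl ether of 12
Conditions: TMSCl, imidazole, CH2Cl2, 0 °C
Reagents that add atoms: chlorotrimethylsilane, C[Si](C)(C)Cl
Why: Silyl ether formation masks the C1 hydroxyl for the enolate step, and the trimethylsilyl group can later be removed without touching the two TBS ethers.

Step 9
Reactants: 13 trimethylsilyl ether of 12
Product: 15 cyclopentanone with quaternary C10 (C14H2OPMB α; C1 arm β), via lithium enolate 14 (not isolated)
Conditions: LiBH(s-Bu)3, THF, −78 °C; then PMBOCH2Cl (freshly prepared), −78 to −30 °C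
Reagents that add atoms: 4-methoxybenzyl chloromethyl ether, COc1ccc(COCCl)cc1
Why: In this conjugate reduction–enolate alkylation hydride adds to C9, the enolate is formed regiospecifically at C10, and the chloromethyl ether should enter on the α face, anti to the C7 arm and the C8 silyloxy group, which fixes the quaternary centre.

Step 10
Reactants: 15 cyclopentanone with quaternary C10
Product: 17 diol (C6 β-hydroxyl and α-vinyl; free C1 hydroxyl), via silylated vinyl carbinol 16 (not isolated)
Conditions: CH2=CHMgBr, CeCl3, THF, −78 to 0 °C; then K2CO3, MeOH, rt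
Reagents that add atoms: vinylmagnesium bromide, C=C[Mg]Br
Why: In this cerium-mediated Grignard 1,2-addition to a hindered, enolisable ketone the vinyl group should enter on the α face, which carries only H7 and the CH2OPMB group, anti to the β-oriented C7 and C1 arms, so that the C6 hydroxyl is β; methanolysis then frees the C1 hydroxyl.

Step 11
Reactants: 17 diol
Product: 18 β-hydroxy ketone (C1 ketone)
Conditions: Dess–Martin periodinane, pyridine, CH2Cl2, 0 °C
Reagents that add atoms: none
Why: Dess–Martin oxidation should affect only the secondary C1 alcohol, the tertiary allylic C6 alcohol being inert, and both C1 epimers give the same ketone.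

Step 12
Reactants: 18 β-hydroxy ketone
Product: 19 trans-fused bicyclo[5.3.0]decenone (C1 ketone, C6 β-hydroxyl, C10 α-CH2OPMB, C4=C5)
Conditions: second-generation Grubbs catalyst [RuCl2(=CHPh)(PCy3)(SIMes)] (5 mol %), toluene (0.005 M), 80 °C
Reagents that add atoms: none
Why: Ring-closing metathesis between the C6 vinyl group and the 1,1-disubstituted alkene should close the cycloheptene, in which C4=C5 is necessarily cis, and since the two arms are trans on the cyclopentane the ring fusion is trans.

Step 13
Reactants: 19 trans-fused bicyclic ketol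
Product: 20 trans-fused 1,6-diol (C1 hydroxyl cis to C14 and anti to the C6 hydroxyl)
Conditions: Me4NBH(OAc)3, MeCN/AcOH, −30 °C
Reagents that add atoms: none
Why: In this Evans–Saksena hydroxyl-directed reduction the borohydride bound to the axial C6 oxygen should deliver hydride to the C1 ketone on that face and give the 1,3-anti diol, i.e. an equatorial C1 hydroxyl cis to the angular C14 arm, which is also the face an external hydride would take to avoid that arm.

Step 14
Reactants: 20 trans-fused 1,6-diol
Product: 21 C1 mesylate of 20 (tertiary C6 hydroxyl free)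
Conditions: MsCl, Et3N, CH2Cl2, −20 °C
Reagents that add atoms: methanesulfonyl chloride, CS(=O)(=O)Cl
Why: Sulfonylation should take place only at the secondary C1 alcohol, with retention at C1, because the tertiary C6 alcohol is unreactive under these conditions.

Step 15
Reactants: 21 C1 mesylate
Product: 23 ten-membered dienone (C6 ketone, ring-cis C4=C5, ring-trans C1=C10), via potassium alkoxide 22 (not isolated)
Conditions: KN(SiMe3)2 (1.05 equiv), THF, −78 to −30 °C; pH 7 buffer at −78 °C
Reagents that add atoms: none
Why: This is a Grob (Wharton-type) fragmentation of a bicyclic 1,3-diol monosulfonate: deprotonation gives alkoxide 22, whose oxygen lone pair pushes the C6–C10 bond electrons into C10–C1 while the mesylate, equatorial and anti-periplanar to C6–C10 in the trans-fused hydroazulene, departs in one concerted event. No bond is formed to close a ring; the ten-membered ring is uncovered by cutting the bond shared by the cyclopentane and the cycloheptene, the closest precedent being the base-induced opening of decalin and hydroazulene γ-sulfonyloxy alkoxides to cyclodecenones. No stereocentre is created: C6, C10 and C1 are erased, and C7 and C8 are carried over unchanged. The C1=C10 geometry is stereospecific, because with the mesylate cis to C14 the ring carbon C2 is anti to C9 in the reacting conformer and only the ring-trans alkene can form, while C4=C5 stays cis as made in the seven-membered ring. Chemoselectivity rests on the silylated C8 oxygen (no second alkoxide that could cleave C9–C10) and on the equatorial leaving group, which the C6 oxygen cannot reach for oxetane formation; one equivalent of base at low temperature should limit enolisation of the β-silyloxy ketone, which is reduced at once in step 16.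

Step 16
Reactants: 23 ten-membered dienone
Product: 24 (6R)-allylic alcohol
Conditions: (R)-2-methyl-CBS-oxazaborolidine (30 mol %), catecholborane, toluene, −78 °C
Reagents that add atoms: none
Why: In this Corey–Bakshi–Shibata reduction, with C5 acting as the larger ketone substituent, the (R)-catalyst should deliver hydride to the face that gives the 6R alcohol (C6–O trans to the C7 arm), and the low temperature protects the β-silyloxy ketone.

Step 17
Reactants: 24 (6R)-allylic alcohol
Product: 25 C6,C12-diol (C8 silyl ether and C14 PMB ether kept)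
Conditions: HF·pyridine, pyridine, THF, 0 °C
Reagents that add atoms: none
Why: Selective desilylation is expected because the primary TBS ether is cleaved much faster than the hindered secondary one under buffered HF·pyridine.

Step 18
Reactants: 25 C6,C12-diol
Product: 27 trans-fused γ-lactone (6,12-olide), via lactol 26 (not isolated)
Conditions: TEMPO (20 mol %), PhI(OAc)2, CH2Cl2, rt
Reagents that add atoms: none
Why: In this TEMPO/PhI(OAc)2 oxidative lactonisation of a 1,4-diol the primary alcohol is oxidised, the aldehyde is captured by the C6 hydroxyl as the lactol and this is oxidised to the lactone, with C6 and C7 unchanged and the silylated C8 oxygen unable to compete.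

Step 19
Reactants: 27 trans-fused γ-lactone
Product: 31 α-methylene lactone, via lactone enolate 28 (not isolated), via Mannich base 29 (not isolated), via ammonium iodide 30 (not isolated)
Conditions: LiN(i-Pr)2, THF, −78 °C; CH2=NMe2+ I−, −78 to 0 °C; then MeI, MeOH, rt; NaHCO3 (aq), CH2Cl2
Reagents that add atoms: N,N-dimethylmethyleneiminium iodide (Eschenmoser's salt), C=[N+](C)C.[I-]
Why: α-Methylenation by the Mannich reaction of the lactone enolate, N-methylation and Hofmann-type elimination should install C13, and C11 becomes trigonal so that no stereocentre remains there.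

Step 20
Reactants: 31 α-methylene lactone
Product: 32 C8 alcohol
Conditions: HF·pyridine, THF, rt
Reagents that add atoms: none
Why: Desilylation of the secondary silyl ether with acidic HF·pyridine should avoid conjugate addition to the methylene lactone and lactone migration to the C8 oxygen.

Step 21
Reactants: 32 C8 alcohol
Product: 33 C8 isobutyrate
Conditions: i-PrCOCl, pyridine, DMAP (cat.), CH2Cl2, 0 °C
Reagents that add atoms: isobutyryl chloride, CC(C)C(=O)Cl
Why: DMAP-catalysed acylation of the secondary alcohol should occur with retention at C8 and faster than any oxa-Michael closure onto C13.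

Step 22
Reactants: 33 C8 isobutyrate
Product: 34 C14 allylic alcohol
Conditions: DDQ, CH2Cl2/pH 7 buffer, 0 °C
Reagents that add atoms: none
Why: Oxidative cleavage of the 4-methoxybenzyl ether by DDQ should free the primary allylic alcohol while leaving the alkenes, the ester and the methylene lactone intact.

Step 23
Reactants: 34 C14 allylic alcohol
Product: 35 target (CNP0247143.1)
Conditions: Ti(OiPr)4, L-(+)-diethyl tartrate, t-BuOOH, 4 Å molecular sieves, CH2Cl2, −20 °C
Reagents that add atoms: tert-butyl hydroperoxide, CC(C)(C)OO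
Why: In this Katsuki–Sharpless asymmetric epoxidation only the alkene of the allylic alcohol (C1=C10) should react, syn-stereospecifically so that C2 and C14 stay cis, and L-(+)-diethyl tartrate directs oxygen to the face that makes C10 S and C1 R, the same sense that gives (2S)-epoxy alcohols from simple allylic alcohols.

**Compound list**

1 | (1R,5S)-2-oxabicyclo[3.3.0]oct-6-en-3-one | O=C1C[C@H]2C=CC[C@H]2O1 | starting material
2 | (1R,2S)-2-(2-hydroxyethyl)cyclopent-3-en-1-ol | OCC[C@H]1C=CC[C@H]1O | intermediate
3 | bis(tert-butyldimethylsilyl) ether of 2 | CC(C)(C)[Si](C)(C)OCC[C@H]1C=CC[C@H]1O[Si](C)(C)C(C)(C)C | intermediate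
4 | α-epoxide of 3 (C6–C10 epoxide trans to the C7 arm and the C8 silyloxy group) | CC(C)(C)[Si](C)(C)OCC[C@H]1[C@@H]2O[C@@H]2C[C@H]1O[Si](C)(C)C(C)(C)C | intermediate
5 | trans hydroxy selenide (C6 α-hydroxyl, C10 β-phenylselanyl; not isolated) | CC(C)(C)[Si](C)(C)OCC[C@H]1[C@H](O)[C@@H]([Se]c2ccccc2)C[C@H]1O[Si](C)(C)C(C)(C)C | intermediate
6 | selenoxide of 5 (not isolated) | CC(C)(C)[Si](C)(C)OCC[C@H]1[C@H](O)[C@@H]([Se](=O)c2ccccc2)C[C@H]1O[Si](C)(C)C(C)(C)C | intermediate
7 | (1R,4R,5S)-4-(tert-butyldimethylsilyloxy)-5-[2-(tert-butyldimethylsilyloxy)ethyl]cyclopent-2-en-1-ol | CC(C)(C)[Si](C)(C)OCC[C@H]1[C@H](O)C=C[C@H]1O[Si](C)(C)C(C)(C)C | intermediate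
8 | (4R,5R)-4-(tert-butyldimethylsilyloxy)-5-[2-(tert-butyldimethylsilyloxy)ethyl]cyclopent-2-en-1-one (cis-4,5) | CC(C)(C)[Si](C)(C)OCC[C@H]1C(=O)C=C[C@H]1O[Si](C)(C)C(C)(C)C | intermediate
9 | 4-methylpent-4-en-1-ol | C=C(C)CCCO | starting material
10 | 4-methylpent-4-enal | C=C(C)CCC=O | intermediate
11 | iodo aldol adduct (C9 iodide, aluminium aldolate in the flask; not isolated) | CC(C)(C)[Si](C)(C)OCC[C@H]1C(=O)C(C(O)CCC(C)=C)C(I)[C@H]1O[Si](C)(C)C(C)(C)C | intermediate
12 | enone 8 with a 1-hydroxy-4-methylpent-4-enyl group at C10 (both C1 epimers) | CC(C)(C)[Si](C)(C)OCC[C@H]1C(=O)C(C(O)CCC(C)=C)=C[C@H]1O[Si](C)(C)C(C)(C)C | intermediate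
13 | trimethylsilyl ether of 12 (both C1 epimers) | CC(C)(C)[Si](C)(C)OCC[C@H]1C(=O)C(C(O[Si](C)(C)C)CCC(C)=C)=C[C@H]1O[Si](C)(C)C(C)(C)C | intermediate
14 | C6–C10 lithium enolate (not isolated) | CC(C)(C)[Si](C)(C)OCC[C@H]1C(O[Li])=C(C(O[Si](C)(C)C)CCC(C)=C)C[C@H]1O[Si](C)(C)C(C)(C)C | intermediate
15 | cyclopentanone with quaternary C10 (C14H2OPMB α, C1 arm β; both C1 epimers) | CC(C)(C)[Si](C)(C)OCC[C@H]1C(=O)[C@@](COCc2ccc(OC)cc2)(C(O[Si](C)(C)C)CCC(C)=C)C[C@H]1O[Si](C)(C)C(C)(C)C | intermediate
16 | C6 vinyl carbinol still silylated at O1 (not isolated) | CC(C)(C)[Si](C)(C)OCC[C@H]1[C@](O)(C=C)[C@@](COCc2ccc(OC)cc2)(C(O[Si](C)(C)C)CCC(C)=C)C[C@H]1O[Si](C)(C)C(C)(C)C | intermediate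
17 | diol: C6 β-hydroxyl and α-vinyl, free C1 hydroxyl (both C1 epimers) | CC(C)(C)[Si](C)(C)OCC[C@H]1[C@](O)(C=C)[C@@](COCc2ccc(OC)cc2)(C(O)CCC(C)=C)C[C@H]1O[Si](C)(C)C(C)(C)C | intermediate
18 | β-hydroxy ketone (C1 ketone, C6 tertiary alcohol) | CC(C)(C)[Si](C)(C)OCC[C@H]1[C@](O)(C=C)[C@@](COCc2ccc(OC)cc2)(C(=O)CCC(C)=C)C[C@H]1O[Si](C)(C)C(C)(C)C | intermediate
19 | trans-fused bicyclo[5.3.0]decenone (C1 ketone, C6 β-hydroxyl, C10 α-CH2OPMB, C4=C5) | C(CO[Si](C)(C)C(C)(C)C)[C@H]1[C@]2(O)C=C(C)CCC(=O)[C@@]2(COCc3ccc(OC)cc3)C[C@H]1O[Si](C)(C)C(C)(C)C | intermediate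
20 | trans-fused 1,6-diol (C1 hydroxyl cis to C14, anti to the C6 hydroxyl) | C(CO[Si](C)(C)C(C)(C)C)[C@H]1[C@]2(O)C=C(C)CC[C@H](O)[C@@]2(COCc3ccc(OC)cc3)C[C@H]1O[Si](C)(C)C(C)(C)C | intermediate
21 | C1 mesylate of 20 (trans-fused hydroazulene, C6 tertiary alcohol, mesylate cis to C14) | C(CO[Si](C)(C)C(C)(C)C)[C@H]1[C@]2(O)C=C(C)CC[C@H](OS(C)(=O)=O)[C@@]2(COCc3ccc(OC)cc3)C[C@H]1O[Si](C)(C)C(C)(C)C | intermediate
22 | potassium C6 alkoxide of 21 (not isolated) | [K+].C(CO[Si](C)(C)C(C)(C)C)[C@H]1[C@]2([O-])C=C(C)CC[C@H](OS(C)(=O)=O)[C@@]2(COCc3ccc(OC)cc3)C[C@H]1O[Si](C)(C)C(C)(C)C | intermediate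
23 | ten-membered dienone (C6 ketone, ring-cis C4=C5, ring-trans C1=C10) | C(CO[Si](C)(C)C(C)(C)C)[C@H]1C(=O)/C=C(/C)CC/C=C(\COCc2ccc(OC)cc2)C[C@H]1O[Si](C)(C)C(C)(C)C | intermediate
24 | (6R)-allylic alcohol | C(CO[Si](C)(C)C(C)(C)C)[C@H]1[C@H](O)/C=C(/C)CC/C=C(\COCc2ccc(OC)cc2)C[C@H]1O[Si](C)(C)C(C)(C)C | intermediate
25 | C6,C12-diol | OCC[C@H]1[C@H](O)/C=C(/C)CC/C=C(\COCc2ccc(OC)cc2)C[C@H]1O[Si](C)(C)C(C)(C)C | intermediate
26 | lactol (C12 hemiacetal to O6; not isolated) | C1C(O)O[C@@H]2/C=C(/C)CC/C=C(\COCc3ccc(OC)cc3)C[C@@H](O[Si](C)(C)C(C)(C)C)[C@@H]12 | intermediate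
27 | trans-fused γ-lactone (6,12-olide) | C1C(=O)O[C@@H]2/C=C(/C)CC/C=C(\COCc3ccc(OC)cc3)C[C@@H](O[Si](C)(C)C(C)(C)C)[C@@H]12 | intermediate
28 | lithium enolate of 27 (not isolated) | C1=C(O[Li])O[C@@H]2/C=C(/C)CC/C=C(\COCc3ccc(OC)cc3)C[C@@H](O[Si](C)(C)C(C)(C)C)[C@@H]12 | intermediate
29 | Mannich base, 11-(dimethylaminomethyl) lactone (not isolated) | CN(C)CC1C(=O)O[C@@H]2/C=C(/C)CC/C=C(\COCc3ccc(OC)cc3)C[C@@H](O[Si](C)(C)C(C)(C)C)[C@@H]12 | intermediate
30 | trimethylammonium iodide of 29 (not isolated) | C[N+](C)(C)CC1C(=O)O[C@@H]2/C=C(/C)CC/C=C(\COCc3ccc(OC)cc3)C[C@@H](O[Si](C)(C)C(C)(C)C)[C@@H]12.[I-] | intermediate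
31 | α-methylene lactone (C8 silyl ether, C14 PMB ether) | C=C1C(=O)O[C@@H]2/C=C(/C)CC/C=C(\COCc3ccc(OC)cc3)C[C@@H](O[Si](C)(C)C(C)(C)C)[C@@H]12 | intermediate
32 | C8 alcohol | C=C1C(=O)O[C@@H]2/C=C(/C)CC/C=C(\COCc3ccc(OC)cc3)C[C@@H](O)[C@@H]12 | intermediate
33 | C8 isobutyrate (C14 PMB ether) | C=C1C(=O)O[C@@H]2/C=C(/C)CC/C=C(\COCc3ccc(OC)cc3)C[C@@H](OC(=O)C(C)C)[C@@H]12 | intermediate
34 | C14 allylic alcohol | C=C1C(=O)O[C@@H]2/C=C(/C)CC/C=C(\CO)C[C@@H](OC(=O)C(C)C)[C@@H]12 | intermediate
35 | CNP0247143.1, (1R,6R,7R,8R,10S)-1,10-epoxy-14-hydroxy-8-isobutyryloxy-germacra-4Z,11(13)-dien-6,12-olide | C=C1C(=O)O[C@@H]2/C=C(/C)CC[C@H]3O[C@]3(CO)C[C@@H](OC(=O)C(C)C)[C@@H]12 | target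

**Step count and risks**

Total: 23 steps. Longest linear sequence: 22 steps (1 to 35; step 6 makes aldehyde 10 on a side branch).

The three steps most likely to fail:

First, step 15. The danger is base-driven decay once the ring is open (enolisation of the new ketone towards C7 with loss of silanolate from C8, or epimerisation at C7) and, if the alkoxide reacts sluggishly, elimination at C1 instead of fragmentation. The fallback does without strong base and changes the leaving group. It sets out from diol 20, which with Tf2O and pyridine in CH2Cl2 at −78 °C should be sulfonylated only at the secondary hydroxyl to give the C1 trifluoromethanesulfonate F1. With this leaving group the neutral tertiary alcohol should fragment on warming to 0 °C, pyridine taking up the proton, and the route is rejoined at dienone 23.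

Second, step 16. The danger is poor or reversed facial selectivity, because the conformation of the ten-membered ring or the branched C7 carbon may outweigh the catalyst. The fallback relies on the ring instead and corrects the result afterwards. It sets out from 23, which is reduced with NaBH4 and CeCl3 in MeOH at −78 °C (Luche reduction, hydride from the open outer face of the ring). If this gives the C6 epimer, the 6S alcohol F2, a Mitsunobu reaction (4-nitrobenzoic acid, PPh3, diisopropyl azodicarboxylate, THF) inverts C6 to the 6R 4-nitrobenzoate F3, and methanolysis (K2CO3, MeOH) returns to alcohol 24.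

Third, step 23. The danger is slow or mismatched oxygen transfer to a cis-substituted allylic alcohol held in a medium ring, together with Lewis-acid-induced transannular opening of the epoxy alcohol. The fallback moves the epoxidation one step earlier and uses substrate control. It sets out from PMB ether 33, whose strained ring-trans C1=C10 bond should be attacked by mCPBA (NaHCO3, CH2Cl2, 0 °C) from its outer face, expected to be the face required, to give the 1R,10S epoxide F4. DDQ (CH2Cl2, pH 7 buffer) then frees the C14 hydroxyl and the route ends at target 35.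

**Further compounds**

F1 | step 15 | C1 trifluoromethanesulfonate of diol 20 | C(CO[Si](C)(C)C(C)(C)C)[C@H]1[C@]2(O)C=C(C)CC[C@H](OS(=O)(=O)C(F)(F)F)[C@@]2(COCc3ccc(OC)cc3)C[C@H]1O[Si](C)(C)C(C)(C)C
F2 | step 16 | 6S epimer of alcohol 24 | C(CO[Si](C)(C)C(C)(C)C)[C@H]1[C@@H](O)/C=C(/C)CC/C=C(\COCc2ccc(OC)cc2)C[C@H]1O[Si](C)(C)C(C)(C)C
F3 | step 16 | 6R 4-nitrobenzoate of alcohol 24 | C(CO[Si](C)(C)C(C)(C)C)[C@H]1[C@H](OC(=O)c2ccc(cc2)[N+](=O)[O-])/C=C(/C)CC/C=C(\COCc3ccc(OC)cc3)C[C@H]1O[Si](C)(C)C(C)(C)C
F4 | step 23 | 1R,10S epoxide of PMB ether 33 | C=C1C(=O)O[C@@H]2/C=C(/C)CC[C@H]3O[C@]3(COCc4ccc(OC)cc4)C[C@@H](OC(=O)C(C)C)[C@@H]12
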